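## Retrosynthetic overview

1. The plan rests on ring A of the flavanone unit. It shares the C4a–C8a edge with pyranone ring C, which holds the only stereocentre (C2). Its triad C5(OH)–C6(aryl)–C7(O) is read as one ketene carbonyl carbon plus the two carbons of an aryl siloxyalkyne, and C8 as a former diazo carbon.
2. Last disconnection: the pyranone ring of the flavone unit is cut at O1''–C2'' and C4''–C4a''. This leads back to a free phenol on the pendant phloroglucinol ring and 3-[4-(benzyloxy)phenyl]propynoic acid (ester, photo-Fries shift, 6-endo closure).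
3. Key disconnection: ring A is cut at C8–C8a, C7–C8, C5–C6 and C4a–C5. The precursors are an enantiopure 6-(diazoacetyl)dihydropyranone and an aryl siloxyalkyne, so the C6–C8'' biaryl bond is traced back to an aryl–alkyne bond.
4. Ring C comes from 4-(benzyloxy)benzaldehyde and the bis(silyl) dienol ether of methyl 2,4-dioxopentanoate by a catalytic asymmetric formal hetero-Diels–Alder reaction. The siloxyalkyne comes from 2,4,6-trihydroxybenzaldehyde by alkyne homologation and acetylide oxidation.
5. Order of ring formation: ring C (step 2), ring A (step 9), flavone pyranone ring (step 14). The three other benzene rings are bought.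

Key step: step 9

Assumption: the SMILES fixes only C2 and leaves the hindered C6–C8'' axis open, so from the key step onwards each compound is carried on as whatever mixture of atropisomers forms (unprimed locants = flavanone unit, double-primed = flavone unit).

## Route

Step 1
Reactants: 1 methyl 2,4-dioxopentanoate
Product: 2 methyl (2Z)-2,4-bis(trimethylsilyloxy)penta-2,4-dienoate
Conditions: TMSOTf (2.3 equiv), Et3N (2.6 equiv), Et2O, 0 °C → rt
Reagents that add atoms: trimethylsilyl trifluoromethanesulfonate, C[Si](C)(C)OS(=O)(=O)C(F)(F)F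
Why: Soft enolisation with a silyl triflate and a tertiary amine, as used for the bis(silyl) dienol ethers of 1,3-diketones: the already enolised C2 oxygen is silylated first, and the C5 methyl group, the only acidic site left, then delivers the terminal silyl enol ether.

Step 2
Reactants: 2 methyl (2Z)-2,4-bis(trimethylsilyloxy)penta-2,4-dienoate; 3 4-(benzyloxy)benzaldehyde
Product: 5 methyl (2S)-2-[4-(benzyloxy)phenyl]-4-oxo-3,4-dihydro-2H-pyran-6-carboxylate, via silylated aldol adduct 4 (not isolated)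
Conditions: (S)-BINOL (20 mol %), Ti(OiPr)4 (10 mol %), 4 Å MS, Et2O, −20 °C; then TFA, CH2Cl2, 0 °C
Reagents that add atoms: none
Why: BINOL–Ti(OiPr)4-catalysed formal hetero-Diels–Alder reaction, known for 1,3-dioxygenated dienes and aromatic aldehydes, which runs as an enantioselective Mukaiyama aldol addition of the terminal CH2 of 2 followed by acid-induced addition–elimination of the benzylic oxygen at the siloxy-bearing carbon; the catalyst sets C2, its (S)-antipode being expected, by analogy with its allyl and enol-silane additions to aromatic aldehydes, to leave the Si face open and so to give (S), which is to be confirmed on 5 before it is recrystallised to enantiopurity.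

Step 3
Reactants: 5 methyl (2S)-2-[4-(benzyloxy)phenyl]-4-oxo-3,4-dihydro-2H-pyran-6-carboxylate
Product: 7 (2S)-2-[4-(benzyloxy)phenyl]-4-oxo-3,4-dihydro-2H-pyran-6-carboxylic acid, via trimethylstannyl ester 6 (not isolated)
Conditions: Me3SnOH (4 equiv), ClCH2CH2Cl, 60 °C; then 1 M HCl wash
Reagents that add atoms: trimethyltin hydroxide, C[Sn](C)(C)O
Why: Ester cleavage with trimethyltin hydroxide, a near-neutral hydrolysis that should spare the base-labile ring, since deprotonation at C3 would open the C2–O bond by beta-elimination and erase the stereocentre.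

Step 4
Reactants: 7 (2S)-2-[4-(benzyloxy)phenyl]-4-oxo-3,4-dihydro-2H-pyran-6-carboxylic acid
Product: 9 (S)-2-[4-(benzyloxy)phenyl]-6-(diazoacetyl)-2,3-dihydro-4H-pyran-4-one, via isobutyl mixed carbonic anhydride 8 (not isolated)
Conditions: i-BuOCOCl, N-methylmorpholine, THF, −20 °C; then CH2N2 (1.5 equiv), Et2O, −20 → 0 °C
Reagents that add atoms: diazomethane, C=[N+]=[N-]; isobutyl chloroformate, CC(C)COC(=O)Cl (its atoms stay only in 8)
Why: Acylation of diazomethane as in the first stage of the Arndt–Eistert sequence; the carbonate leaving group takes up the proton, so little more than one equivalent of diazomethane is needed, and this, the low temperature and the donor-substituted, trisubstituted C5=C6 bond should hold back dipolar cycloaddition to the enone.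

Step 5
Reactants: 10 2,4,6-trihydroxybenzaldehyde
Product: 11 2,4-bis(benzyloxy)-6-hydroxybenzaldehyde
Conditions: BnBr (2.05 equiv), K2CO3, DMF, rt
Reagents that add atoms: benzyl bromide, BrCc1ccccc1
Why: Williamson ether synthesis under stoichiometric control: the 4-OH and one of the two equivalent ortho hydroxyls are alkylated, while the last one is held in a hydrogen bond to the formyl oxygen and reacts far more slowly.

Step 6
Reactants: 11 2,4-bis(benzyloxy)-6-hydroxybenzaldehyde
Product: 12 2,4-bis(benzyloxy)-6-(methoxymethoxy)benzaldehyde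
Conditions: NaH, MOMCl, DMF, 0 °C → rt
Reagents that add atoms: chloromethyl methyl ether, COCCl
Why: Williamson-type O-alkylation after full deprotonation, which breaks the chelate; the resulting acetal is orthogonal to the benzyl and silyl ethers used later.

Step 7
Reactants: 12 2,4-bis(benzyloxy)-6-(methoxymethoxy)benzaldehyde
Product: 13 1,5-bis(benzyloxy)-2-ethynyl-3-(methoxymethoxy)benzene
Conditions: dimethyl (1-diazo-2-oxopropyl)phosphonate, K2CO3, MeOH–THF, rt
Reagents that add atoms: dimethyl (1-diazo-2-oxopropyl)phosphonate, CC(=O)C(=[N+]=[N-])P(=O)(OC)OC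
Why: Seyferth–Gilbert homologation in its Ohira–Bestmann form, which turns aryl aldehydes into terminal alkynes under mild carbonate conditions that leave benzyl and MOM ethers alone.

Step 8
Reactants: 13 1,5-bis(benzyloxy)-2-ethynyl-3-(methoxymethoxy)benzene
Product: 16 {[2,4-bis(benzyloxy)-6-(methoxymethoxy)phenyl]ethynyloxy}triisopropylsilane, via lithium acetylide 14 (not isolated), via lithium ynolate 15 (not isolated)
Conditions: n-BuLi, THF, −78 °C; t-BuOOLi (from t-BuOOH, LiN(SiMe3)2), −78 → 0 °C; TIPSOTf, −78 → 0 °C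
Reagents that add atoms: tert-butyl hydroperoxide, CC(C)(C)OO; triisopropylsilyl trifluoromethanesulfonate, CC(C)[Si](OS(=O)(=O)C(F)(F)F)(C(C)C)C(C)C; n-butyllithium, [Li]CCCC (lithium of 14 and 15 only)
Why: Oxidation of a lithium acetylide by lithium tert-butyl peroxide to the ynolate followed by O-silylation with a bulky silyl triflate, a known entry to triisopropylsiloxyalkynes; it is preferred to a Kowalski ester homologation because the reacting carbon lies two atoms away from the di-ortho-substituted ring instead of being a carbonyl carbon buried between two alkoxy groups.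

Step 9
Reactants: 9 (S)-2-[4-(benzyloxy)phenyl]-6-(diazoacetyl)-2,3-dihydro-4H-pyran-4-one; 16 {[2,4-bis(benzyloxy)-6-(methoxymethoxy)phenyl]ethynyloxy}triisopropylsilane
Product: 20 (2S)-2-[4-(benzyloxy)phenyl]-6-[2,4-bis(benzyloxy)-6-(methoxymethoxy)phenyl]-5-hydroxy-7-(triisopropylsilyloxy)chroman-4-one, via vinylketene 17 (not isolated), via 4-vinylcyclobutenone 18 (not isolated), via dienylketene 19 (not isolated)
Conditions: 16 (1.3 equiv), hν (405 nm LED), degassed ClCH2CH2Cl, rt; then 80 °C, dark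
Reagents that add atoms: none
Why: Proposed new method: light that only the diazo chromophore absorbs expels N2 and moves pyranone C6 onto the former diazo carbon (Wolff rearrangement, bond C8–C8a) to give vinylketene 17, whose carbonyl carbon (future C5) is attacked by the aryl-bearing carbon of 16 in a [2+2] cycloaddition (bonds C5–C6 and C7–C8) that gives 4-vinylcyclobutenone 18. Heating opens 18 in a four-electron conrotatory process to dienylketene 19, and ring A is closed by a six-electron disrotatory electrocyclisation between the ketene carbon C5 and C4a, after which the proton on C4a moves to oxygen and the ring becomes aromatic with its 5-OH hydrogen-bonded to the C4 carbonyl. The closest known reaction type is the Danheiser benzannulation of cycloalkenyl and aryl diazomethyl ketones with alkyl-substituted triisopropylsiloxyalkynes; what has not been shown is a vinylketene built into a dihydropyranone (a vinylogous ester) and a siloxyalkyne that carries a 2,6-dioxygenated aryl group. The selectivity needed is the orientation of the [2+2] step, and it is secured by the oxygen donor of 16, which makes only the remote, aryl-bearing carbon nucleophilic, so that the aryl ring must end on C6 between the new 5-OH and the 7-siloxy group; in the closure C4a is the donor-activated alpha carbon of the vinylogous ester and matches the electrophilic ketene carbon, while the C4 carbonyl is held trans to the ketene across the ring double bond and cannot intercept it. No stereocentre is created in 20 (the one in 18 is lost on ring opening), and C2 should stay intact because the medium holds neither acid nor base, the enone of 9 is transparent at 405 nm, and 20 sheds excitation by proton transfer within its chelate. The four ortho substituents of the biaryl axis meet only in the exergonic aromatisation, since the bond itself enters as an unhindered aryl–alkyne bond.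

Step 10
Reactants: 20 (2S)-2-[4-(benzyloxy)phenyl]-6-[2,4-bis(benzyloxy)-6-(methoxymethoxy)phenyl]-5-hydroxy-7-(triisopropylsilyloxy)chroman-4-one
Product: 21 (2S)-2-[4-(benzyloxy)phenyl]-6-[2,4-bis(benzyloxy)-6-hydroxyphenyl]-5-hydroxy-7-(triisopropylsilyloxy)chroman-4-one
Conditions: HCl (1.25 M in MeOH), CH2Cl2, 0 °C → rt
Reagents that add atoms: none
Why: Acid-catalysed transacetalisation of the aryl MOM ether to methanol, mild enough for the aryl TIPS ether, the benzyl ethers and the C2 centre, which is labile mainly to base.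

Step 11
Reactants: 22 1-(benzyloxy)-4-ethynylbenzene
Product: 25 3-[4-(benzyloxy)phenyl]prop-2-ynoic acid, via lithium acetylide 23 (not isolated), via lithium propynoate 24 (not isolated)
Conditions: n-BuLi, THF, −78 °C; CO2; then 1 M HCl
Reagents that add atoms: carbon dioxide, O=C=O; n-butyllithium, [Li]CCCC (lithium of 23 and 24 only)
Why: Carboxylation of a lithium acetylide with CO2, the standard route to arylpropynoic acids.

Step 12
Reactants: 21 (2S)-2-[4-(benzyloxy)phenyl]-6-[2,4-bis(benzyloxy)-6-hydroxyphenyl]-5-hydroxy-7-(triisopropylsilyloxy)chroman-4-one; 25 3-[4-(benzyloxy)phenyl]prop-2-ynoic acid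
Product: 26 3,5-bis(benzyloxy)-2-[(2S)-2-[4-(benzyloxy)phenyl]-5-hydroxy-4-oxo-7-(triisopropylsilyloxy)chroman-6-yl]phenyl 3-[4-(benzyloxy)phenyl]prop-2-ynoate
Conditions: DCC, DMAP (10 mol %), CH2Cl2, 0 °C
Reagents that add atoms: none
Why: Steglich esterification; of the two phenols only the one on the pendant ring is free to react, because the 5-OH is tied up in the chelate with the C4 carbonyl and is flanked by the aryl group.

Step 13
Reactants: 26 3,5-bis(benzyloxy)-2-[(2S)-2-[4-(benzyloxy)phenyl]-5-hydroxy-4-oxo-7-(triisopropylsilyloxy)chroman-6-yl]phenyl 3-[4-(benzyloxy)phenyl]prop-2-ynoate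
Product: 27 (2S)-2-[4-(benzyloxy)phenyl]-6-{4,6-bis(benzyloxy)-3-[3-(4-(benzyloxy)phenyl)prop-2-ynoyl]-2-hydroxyphenyl}-5-hydroxy-7-(triisopropylsilyloxy)chroman-4-one
Conditions: hν (300 nm), degassed benzene, rt
Reagents that add atoms: none
Why: Photo-Fries rearrangement, known to turn aryl 3-arylpropynoates into o-hydroxyaryl ethynyl ketones by homolysis of the ArO–acyl bond and recombination in the solvent cage; one ortho carbon is the biaryl carbon, so only the future C4a'' is open next to the oxygen, the para carbon between two benzyloxy groups is the more remote and more crowded competitor, and the chelated flavanone chromophore should only waste light.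

Step 14
Reactants: 27 (2S)-2-[4-(benzyloxy)phenyl]-6-{4,6-bis(benzyloxy)-3-[3-(4-(benzyloxy)phenyl)prop-2-ynoyl]-2-hydroxyphenyl}-5-hydroxy-7-(triisopropylsilyloxy)chroman-4-one
Product: 28 (2S)-2-[4-(benzyloxy)phenyl]-6-[5,7-bis(benzyloxy)-2-(4-(benzyloxy)phenyl)-4-oxo-4H-chromen-8-yl]-5-hydroxy-7-(triisopropylsilyloxy)chroman-4-one
Conditions: DMAP (20 mol %), DMF, rt
Reagents that add atoms: none
Why: DMAP-catalysed 6-endo-dig cyclisation of an o-alkynoylphenol (conjugate addition of the catalyst, then addition–elimination by the phenol), known to give flavones without the 5-exo isomer, and chosen instead of carbonate or alkoxide bases so that ring C of the flavanone is not opened at C2–O.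

Step 15
Reactants: 28 (2S)-2-[4-(benzyloxy)phenyl]-6-[5,7-bis(benzyloxy)-2-(4-(benzyloxy)phenyl)-4-oxo-4H-chromen-8-yl]-5-hydroxy-7-(triisopropylsilyloxy)chroman-4-one
Product: 29 (2S)-2-[4-(benzyloxy)phenyl]-6-[5,7-bis(benzyloxy)-2-(4-(benzyloxy)phenyl)-4-oxo-4H-chromen-8-yl]-5,7-dihydroxychroman-4-one
Conditions: TBAF, AcOH (1:1), THF, 0 °C
Reagents that add atoms: none
Why: Fluoride cleavage of an aryl silyl ether, buffered with acetic acid so that no basic fluoride or free phenoxide can open ring C by beta-elimination.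

Step 16
Reactants: 29 (2S)-2-[4-(benzyloxy)phenyl]-6-[5,7-bis(benzyloxy)-2-(4-(benzyloxy)phenyl)-4-oxo-4H-chromen-8-yl]-5,7-dihydroxychroman-4-one
Product: 30 CNP0154104.1, (2S)-6-[5,7-dihydroxy-2-(4-hydroxyphenyl)-4-oxo-4H-chromen-8-yl]-5,7-dihydroxy-2-(4-hydroxyphenyl)chroman-4-one
Conditions: H2 (1 atm), 10% Pd/C, EtOAc–THF, rt
Reagents that add atoms: none
Why: Catalytic hydrogenolysis of the four benzyl aryl ethers under neutral conditions, which should be faster than reduction of the flavone C2''=C3'' bond or cleavage of the benzylic C2–O bond if the reaction is stopped after four equivalents of hydrogen, and which leaves C2 untouched.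

## Compound list

1 | methyl 2,4-dioxopentanoate | COC(=O)C(=O)CC(C)=O | starting material
2 | methyl (2Z)-2,4-bis(trimethylsilyloxy)penta-2,4-dienoate | COC(=O)/C(O[Si](C)(C)C)=C/C(=C)O[Si](C)(C)C | intermediate
3 | 4-(benzyloxy)benzaldehyde | O=Cc1ccc(OCc2ccccc2)cc1 | starting material
4 | methyl (2Z,6S)-6-[4-(benzyloxy)phenyl]-4-oxo-2,6-bis(trimethylsilyloxy)hex-2-enoate | COC(=O)/C(O[Si](C)(C)C)=C/C(=O)C[C@H](O[Si](C)(C)C)c1ccc(OCc2ccccc2)cc1 | intermediate
5 | methyl (2S)-2-[4-(benzyloxy)phenyl]-4-oxo-3,4-dihydro-2H-pyran-6-carboxylate | O=C1C[C@@H](c2ccc(OCc3ccccc3)cc2)OC(C(=O)OC)=C1 | intermediate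
6 | trimethylstannyl (2S)-2-[4-(benzyloxy)phenyl]-4-oxo-3,4-dihydro-2H-pyran-6-carboxylate | O=C1C[C@@H](c2ccc(OCc3ccccc3)cc2)OC(C(=O)O[Sn](C)(C)C)=C1 | intermediate
7 | (2S)-2-[4-(benzyloxy)phenyl]-4-oxo-3,4-dihydro-2H-pyran-6-carboxylic acid | O=C1C[C@@H](c2ccc(OCc3ccccc3)cc2)OC(C(=O)O)=C1 | intermediate
8 | (2S)-2-[4-(benzyloxy)phenyl]-4-oxo-3,4-dihydro-2H-pyran-6-carboxylic isobutyl carbonic anhydride | O=C1C[C@@H](c2ccc(OCc3ccccc3)cc2)OC(C(=O)OC(=O)OCC(C)C)=C1 | intermediate
9 | (S)-2-[4-(benzyloxy)phenyl]-6-(diazoacetyl)-2,3-dihydro-4H-pyran-4-one | O=C1C[C@@H](c2ccc(OCc3ccccc3)cc2)OC(C(=O)C=[N+]=[N-])=C1 | intermediate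
10 | 2,4,6-trihydroxybenzaldehyde | O=Cc1c(O)cc(O)cc1O | starting material
11 | 2,4-bis(benzyloxy)-6-hydroxybenzaldehyde | O=Cc1c(O)cc(OCc2ccccc2)cc1OCc1ccccc1 | intermediate
12 | 2,4-bis(benzyloxy)-6-(methoxymethoxy)benzaldehyde | COCOc1cc(OCc2ccccc2)cc(OCc2ccccc2)c1C=O | intermediate
13 | 1,5-bis(benzyloxy)-2-ethynyl-3-(methoxymethoxy)benzene | COCOc1cc(OCc2ccccc2)cc(OCc2ccccc2)c1C#C | intermediate
14 | lithium [2,4-bis(benzyloxy)-6-(methoxymethoxy)phenyl]acetylide | COCOc1cc(OCc2ccccc2)cc(OCc2ccccc2)c1C#C[Li] | intermediate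
15 | lithium [2,4-bis(benzyloxy)-6-(methoxymethoxy)phenyl]ethynolate | COCOc1cc(OCc2ccccc2)cc(OCc2ccccc2)c1C#CO[Li] | intermediate
16 | {[2,4-bis(benzyloxy)-6-(methoxymethoxy)phenyl]ethynyloxy}triisopropylsilane | COCOc1cc(OCc2ccccc2)cc(OCc2ccccc2)c1C#CO[Si](C(C)C)(C(C)C)C(C)C | intermediate
17 | (S)-2-[4-(benzyloxy)phenyl]-6-(2-oxoethenyl)-2,3-dihydro-4H-pyran-4-one (vinylketene) | O=C1C[C@@H](c2ccc(OCc3ccccc3)cc2)OC(C=C=O)=C1 | intermediate
18 | (2S)-2-[4-(benzyloxy)phenyl]-6-{3-[2,4-bis(benzyloxy)-6-(methoxymethoxy)phenyl]-4-oxo-2-(triisopropylsilyloxy)cyclobut-2-en-1-yl}-2,3-dihydro-4H-pyran-4-one (ring carbon C1 of the cyclobutenone unassigned) | O=C1C[C@@H](c2ccc(OCc3ccccc3)cc2)OC(C2C(=O)C(c3c(OCOC)cc(OCc4ccccc4)cc3OCc3ccccc3)=C2O[Si](C(C)C)(C(C)C)C(C)C)=C1 | intermediate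
19 | (2S)-2-[4-(benzyloxy)phenyl]-6-{(1E)-3-[2,4-bis(benzyloxy)-6-(methoxymethoxy)phenyl]-4-oxo-2-(triisopropylsilyloxy)buta-1,3-dien-1-yl}-2,3-dihydro-4H-pyran-4-one (dienylketene) | O=C1C[C@@H](c2ccc(OCc3ccccc3)cc2)OC(/C=C(\C(=C=O)c2c(OCOC)cc(OCc3ccccc3)cc2OCc2ccccc2)O[Si](C(C)C)(C(C)C)C(C)C)=C1 | intermediate
20 | (2S)-2-[4-(benzyloxy)phenyl]-6-[2,4-bis(benzyloxy)-6-(methoxymethoxy)phenyl]-5-hydroxy-7-(triisopropylsilyloxy)chroman-4-one | O=C1C[C@@H](c2ccc(OCc3ccccc3)cc2)Oc2cc(O[Si](C(C)C)(C(C)C)C(C)C)c(-c3c(OCOC)cc(OCc4ccccc4)cc3OCc3ccccc3)c(O)c21 | intermediate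
21 | (2S)-2-[4-(benzyloxy)phenyl]-6-[2,4-bis(benzyloxy)-6-hydroxyphenyl]-5-hydroxy-7-(triisopropylsilyloxy)chroman-4-one | O=C1C[C@@H](c2ccc(OCc3ccccc3)cc2)Oc2cc(O[Si](C(C)C)(C(C)C)C(C)C)c(-c3c(O)cc(OCc4ccccc4)cc3OCc3ccccc3)c(O)c21 | intermediate
22 | 1-(benzyloxy)-4-ethynylbenzene | C#Cc1ccc(OCc2ccccc2)cc1 | starting material
23 | lithium [4-(benzyloxy)phenyl]acetylide | [Li]C#Cc1ccc(OCc2ccccc2)cc1 | intermediate
24 | lithium 3-[4-(benzyloxy)phenyl]prop-2-ynoate | [Li+].[O-]C(=O)C#Cc1ccc(OCc2ccccc2)cc1 | intermediate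
25 | 3-[4-(benzyloxy)phenyl]prop-2-ynoic acid | OC(=O)C#Cc1ccc(OCc2ccccc2)cc1 | intermediate
26 | 3,5-bis(benzyloxy)-2-[(2S)-2-[4-(benzyloxy)phenyl]-5-hydroxy-4-oxo-7-(triisopropylsilyloxy)chroman-6-yl]phenyl 3-[4-(benzyloxy)phenyl]prop-2-ynoate | O=C1C[C@@H](c2ccc(OCc3ccccc3)cc2)Oc2cc(O[Si](C(C)C)(C(C)C)C(C)C)c(-c3c(OC(=O)C#Cc4ccc(OCc5ccccc5)cc4)cc(OCc4ccccc4)cc3OCc3ccccc3)c(O)c21 | intermediate
27 | (2S)-2-[4-(benzyloxy)phenyl]-6-{4,6-bis(benzyloxy)-3-[3-(4-(benzyloxy)phenyl)prop-2-ynoyl]-2-hydroxyphenyl}-5-hydroxy-7-(triisopropylsilyloxy)chroman-4-one | O=C1C[C@@H](c2ccc(OCc3ccccc3)cc2)Oc2cc(O[Si](C(C)C)(C(C)C)C(C)C)c(-c3c(O)c(C(=O)C#Cc4ccc(OCc5ccccc5)cc4)c(OCc4ccccc4)cc3OCc3ccccc3)c(O)c21 | intermediate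
28 | (2S)-2-[4-(benzyloxy)phenyl]-6-[5,7-bis(benzyloxy)-2-(4-(benzyloxy)phenyl)-4-oxo-4H-chromen-8-yl]-5-hydroxy-7-(triisopropylsilyloxy)chroman-4-one | O=C1C[C@@H](c2ccc(OCc3ccccc3)cc2)Oc2cc(O[Si](C(C)C)(C(C)C)C(C)C)c(-c3c(OCc4ccccc4)cc(OCc4ccccc4)c4c(=O)cc(-c5ccc(OCc6ccccc6)cc5)oc34)c(O)c21 | intermediate
29 | (2S)-2-[4-(benzyloxy)phenyl]-6-[5,7-bis(benzyloxy)-2-(4-(benzyloxy)phenyl)-4-oxo-4H-chromen-8-yl]-5,7-dihydroxychroman-4-one | O=C1C[C@@H](c2ccc(OCc3ccccc3)cc2)Oc2cc(O)c(-c3c(OCc4ccccc4)cc(OCc4ccccc4)c4c(=O)cc(-c5ccc(OCc6ccccc6)cc5)oc34)c(O)c21 | intermediate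
30 | CNP0154104.1, (2S)-6-[5,7-dihydroxy-2-(4-hydroxyphenyl)-4-oxo-4H-chromen-8-yl]-5,7-dihydroxy-2-(4-hydroxyphenyl)chroman-4-one | O=C1C[C@@H](c2ccc(O)cc2)Oc2cc(O)c(-c3c(O)cc(O)c4c(=O)cc(-c5ccc(O)cc5)oc34)c(O)c21 | target

## Step count and risks

Total step count: 16.
Longest linear sequence: 11 (steps 1–4, 9, 10, 12–16; the branch through steps 5–8 is equally long).

**1. Step 9 (key step).**
- What may go wrong: capture of the vinylketene by the hindered alkyne may be too slow. Ketene dimerisation, hydration by adventitious water or carbene side reactions would then consume the diazoketone. The sequence may also stall before the four-membered ring opens.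
- Fallback, known chemistry only: the biaryl bond is made by base-free cross-coupling on a ready-made flavanone. It sets out from 12 and comes back at 20.
- Aryl partner:
  - Pinnick oxidation of 12 (NaClO2, NaH2PO4, 2-methylbut-2-ene, t-BuOH–H2O) gives 2,4-bis(benzyloxy)-6-(methoxymethoxy)benzoic acid F1.
  - Decarboxylative iodination (I2, K3PO4, MeCN, 100 °C), known for 2,6-dialkoxybenzoic acids, gives 1,5-bis(benzyloxy)-2-iodo-3-(methoxymethoxy)benzene F2.
  - Insertion of zinc dust in the presence of LiCl (THF, 50 °C) gives [2,4-bis(benzyloxy)-6-(methoxymethoxy)phenyl]zinc iodide F3.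
- Flavanone partner, from commercial (2S)-naringenin:
  - Silylation at the most acidic 7-OH (TIPSCl, imidazole, DMF, 0 °C) gives (2S)-5-hydroxy-2-(4-hydroxyphenyl)-7-(triisopropylsilyloxy)chroman-4-one F4.
  - Benzylation at the 4'-OH under neutral Mitsunobu conditions (BnOH, PPh3, DIAD, THF) gives (2S)-2-[4-(benzyloxy)phenyl]-5-hydroxy-7-(triisopropylsilyloxy)chroman-4-one F5.
  - Iodination next to the chelated 5-OH (benzyltrimethylammonium dichloroiodate, CaCO3, CH2Cl2–MeOH) gives (2S)-2-[4-(benzyloxy)phenyl]-5-hydroxy-6-iodo-7-(triisopropylsilyloxy)chroman-4-one F6.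
- Union: Negishi coupling of F6 with an excess of F3 (Pd2(dba)3, RuPhos, THF, 60 °C) gives 20. This catalyst system is known for tetra-ortho-substituted biaryls and tolerates acidic OH groups.

**2. Step 13 (photo-Fries shift).**
- What may go wrong: the acyl radical may recombine at the para carbon or escape from the solvent cage with loss of the acyl group. The flavanone chromophore may screen the light. Long irradiation may slowly erode C2 or the benzyl ethers.
- Fallback: the acyl carbon is brought in by palladium-catalysed carbonylation instead of by acyl migration. It sets out from 21, skips step 12 and comes back at 27.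
- Iodination of 21 with one equivalent of NIS (CH2Cl2, −20 °C) should occur on the more electron-rich pendant ring next to its free OH, as 2-hydroxy-4,6-dialkoxyaryl compounds do. It gives (2S)-2-[4-(benzyloxy)phenyl]-6-[4,6-bis(benzyloxy)-2-hydroxy-3-iodophenyl]-5-hydroxy-7-(triisopropylsilyloxy)chroman-4-one F7.
- Carbonylative Sonogashira coupling of F7 with alkyne 22 (CO 1 atm, PdCl2(PPh3)2, CuI, Et3N, THF, rt) then gives ynone 27.

**3. Step 4 (diazoketone formation).**
- What may go wrong: dipolar cycloaddition of diazomethane to the C5=C6 bond may compete with acylation. Attack may also occur at the carbonate carbonyl of the mixed anhydride.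
- Fallback: the diazo group is installed by diazo transfer, so that no free diazoalkane meets the enone. It sets out from 7 and comes back at 9.
- 1-Chloro-N,N,2-trimethylprop-1-en-1-amine (CH2Cl2, 0 °C) converts 7 under neutral conditions into (2S)-2-[4-(benzyloxy)phenyl]-4-oxo-3,4-dihydro-2H-pyran-6-carbonyl chloride F8.
- Stille acylation (Me4Sn, PdCl2(PPh3)2, THF, 60 °C) gives (2S)-6-acetyl-2-[4-(benzyloxy)phenyl]-2,3-dihydro-4H-pyran-4-one F9.
- F9 is treated with LiN(SiMe3)2 and then CF3CO2CH2CF3 at −78 °C. The acetyl group is the more acidic site, because the C4 carbonyl is deactivated as a vinylogous ester. The product is (2S)-2-[4-(benzyloxy)phenyl]-6-(4,4,4-trifluoro-3-oxobutanoyl)-2,3-dihydro-4H-pyran-4-one F10, which is used crude.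
- Detrifluoroacetylative diazo transfer (MsN3, Et3N, H2O, MeCN, rt) then gives 9.

## Further compounds

F1 | step 9 | 2,4-bis(benzyloxy)-6-(methoxymethoxy)benzoic acid | COCOc1cc(OCc2ccccc2)cc(OCc2ccccc2)c1C(=O)O
F2 | step 9 | 1,5-bis(benzyloxy)-2-iodo-3-(methoxymethoxy)benzene | COCOc1cc(OCc2ccccc2)cc(OCc2ccccc2)c1I
F3 | step 9 | [2,4-bis(benzyloxy)-6-(methoxymethoxy)phenyl]zinc iodide | COCOc1cc(OCc2ccccc2)cc(OCc2ccccc2)c1[Zn]I
F4 | step 9 | (2S)-5-hydroxy-2-(4-hydroxyphenyl)-7-(triisopropylsilyloxy)chroman-4-one | O=C1C[C@@H](c2ccc(O)cc2)Oc2cc(O[Si](C(C)C)(C(C)C)C(C)C)cc(O)c21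
F5 | step 9 | (2S)-2-[4-(benzyloxy)phenyl]-5-hydroxy-7-(triisopropylsilyloxy)chroman-4-one | O=C1C[C@@H](c2ccc(OCc3ccccc3)cc2)Oc2cc(O[Si](C(C)C)(C(C)C)C(C)C)cc(O)c21
F6 | step 9 | (2S)-2-[4-(benzyloxy)phenyl]-5-hydroxy-6-iodo-7-(triisopropylsilyloxy)chroman-4-one | O=C1C[C@@H](c2ccc(OCc3ccccc3)cc2)Oc2cc(O[Si](C(C)C)(C(C)C)C(C)C)c(I)c(O)c21
F7 | step 13 | (2S)-2-[4-(benzyloxy)phenyl]-6-[4,6-bis(benzyloxy)-2-hydroxy-3-iodophenyl]-5-hydroxy-7-(triisopropylsilyloxy)chroman-4-one | O=C1C[C@@H](c2ccc(OCc3ccccc3)cc2)Oc2cc(O[Si](C(C)C)(C(C)C)C(C)C)c(-c3c(O)c(I)c(OCc4ccccc4)cc3OCc3ccccc3)c(O)c21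
F8 | step 4 | (2S)-2-[4-(benzyloxy)phenyl]-4-oxo-3,4-dihydro-2H-pyran-6-carbonyl chloride | O=C1C[C@@H](c2ccc(OCc3ccccc3)cc2)OC(C(=O)Cl)=C1
F9 | step 4 | (2S)-6-acetyl-2-[4-(benzyloxy)phenyl]-2,3-dihydro-4H-pyran-4-one | O=C1C[C@@H](c2ccc(OCc3ccccc3)cc2)OC(C(C)=O)=C1
F10 | step 4 | (2S)-2-[4-(benzyloxy)phenyl]-6-(4,4,4-trifluoro-3-oxobutanoyl)-2,3-dihydro-4H-pyran-4-one | O=C1C[C@@H](c2ccc(OCc3ccccc3)cc2)OC(C(=O)CC(=O)C(F)(F)F)=C1
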